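**Retrosynthetic overview**

- Ascomindone B is a 2,3-diaryl-1-indenone: ring C is C1(=O)–C2=C3–C3a–C7a, fused to ring E. Ring B (which carries ring A through an ether oxygen) sits on C2, ring D on C3. The last step only removes five MOM ethers.
- Ring C is closed last, in one operation from a (Z)-3-arylidenephthalide and lithiated orcinol bis-MOM ether: the C3–ring D bond (aryllithium addition) and the C2=C3 bond (intramolecular aldol condensation). The phthalide is a temporary ring; its lactone carbonyl becomes C3 and its enol carbon becomes C1.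
- Enabling feature: C1 and C3 sit on adjacent carbons of ring E (C7a, C3a) as a masked ortho-diacyl unit, C2 lies between the C1 carbonyl and ring B (enolisable), and ring D is attached through the carbon between its two oxygens (lithiated directly between two OMOM groups). C3 sits on the ring E carbon ortho to C4–OH and para to C6–OMe, so it is a resorcylate carbonyl and the OH/OMe pattern follows from chelation-controlled demethylation.
- The phthalide comes from 5-exo-dig lactonisation of an alkynyl diacid, made by two Sonogashira couplings. Rings B and E share one pattern (C at 1, X at 2, OH at 3, OMe at 5), so one bromoaldehyde serves twice: ring E keeps the formyl carbon (→ C3), ring B exchanges it for oxygen by Baeyer–Villiger oxidation (→ ether O).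
- The diaryl ether is made by SNAr of the ring B phenol on a ring A fluoroaldehyde. Rings A, B, D and E are bought as benzenes; the lactone ring forms in step 11 and opens in step 13, where ring C closes.

Key step: step 13

Remark on the chemistry: the three aromatic starting materials are taken as purchasable. The target is achiral; the Z enol-lactone double bond and the two transient stereocentres formed on the way do not survive.

**Route**

Step 1
Reactants: 1 2-bromo-4,6-dimethoxybenzaldehyde
Product: 2 2-bromo-6-hydroxy-4-methoxybenzaldehyde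
Conditions: BCl3 (1.2 equiv), CH2Cl2, −78 → 0 °C; H2O
Reagents that add atoms: none
Why: Chelation-controlled Lewis-acid ether cleavage: BCl3 binds the formyl oxygen and removes only the methyl group of the ortho OMe through a six-membered chelate, so the para OMe stays.

Step 2
Reactants: 2 2-bromo-6-hydroxy-4-methoxybenzaldehyde
Product: 3 2-bromo-4-methoxy-6-(methoxymethoxy)benzaldehyde
Conditions: MOMCl, i-Pr2NEt, CH2Cl2, 0 °C → rt
Reagents that add atoms: chloromethyl methyl ether (MOMCl), COCCl
Why: O-alkylation of the phenol (MOM protection) gives a base-stable acetal that lasts until the final acid treatment.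

Step 3
Reactants: 3 2-bromo-4-methoxy-6-(methoxymethoxy)benzaldehyde
Product: 5 2-bromo-4-methoxy-6-(methoxymethoxy)phenol, via aryl formate 4 (not isolated)
Conditions: mCPBA, CH2Cl2, 0 °C → rt; then K2CO3 (cat.), MeOH, rt
Reagents that add atoms: 3-chloroperoxybenzoic acid (mCPBA), OOC(=O)c1cccc(Cl)c1
Why: Baeyer–Villiger oxidation (Dakin-type): the aryl group, made electron-rich by ortho and para oxygen donors, migrates in preference to hydride, and methanolysis of the formate frees the phenol that becomes the ether oxygen on ring B.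

Step 4
Reactants: 6 3-fluoro-5-methylphenol
Product: 7 1-fluoro-3-(methoxymethoxy)-5-methylbenzene
Conditions: MOMCl, i-Pr2NEt, CH2Cl2, 0 °C → rt
Reagents that add atoms: chloromethyl methyl ether (MOMCl), COCCl
Why: MOM protection by O-alkylation, which also installs the directing group for the next step.

Step 5
Reactants: 7 1-fluoro-3-(methoxymethoxy)-5-methylbenzene
Product: 9 2-fluoro-6-(methoxymethoxy)-4-methylbenzaldehyde, via aryllithium 8 (not isolated)
Conditions: n-BuLi, THF, −78 °C; DMF, −78 °C → rt; H2O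
Reagents that add atoms: N,N-dimethylformamide, CN(C)C=O
Why: Directed ortho-metalation occurs at the one carbon flanked by both F and OMOM (cooperating directors), and formylation with DMF at −78 °C outruns loss of LiF to an aryne.

Step 6
Reactants: 5 2-bromo-4-methoxy-6-(methoxymethoxy)phenol; 9 2-fluoro-6-(methoxymethoxy)-4-methylbenzaldehyde
Product: 10 2-[2-bromo-4-methoxy-6-(methoxymethoxy)phenoxy]-6-(methoxymethoxy)-4-methylbenzaldehyde
Conditions: Cs2CO3, DMF, 80 °C, under N2
Reagents that add atoms: none
Why: Nucleophilic aromatic substitution (addition–elimination): the formyl group ortho to fluorine stabilises the Meisenheimer intermediate, and the OMOM group sits on a carbon that bears no negative charge and so does not deactivate the ring.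

Step 7
Reactants: 10 2-[2-bromo-4-methoxy-6-(methoxymethoxy)phenoxy]-6-(methoxymethoxy)-4-methylbenzaldehyde
Product: 11 2-{4-methoxy-2-(methoxymethoxy)-6-[(trimethylsilyl)ethynyl]phenoxy}-6-(methoxymethoxy)-4-methylbenzaldehyde
Conditions: trimethylsilylacetylene, PdCl2(PhCN)2 (cat.), P(t-Bu)3 (cat.), CuI (cat.), i-Pr2NH, 1,4-dioxane, 50 °C
Reagents that add atoms: trimethylsilylacetylene, C#C[Si](C)(C)C
Why: Sonogashira coupling; the bulky, electron-rich phosphine is chosen because oxidative addition into this electron-rich bromide next to an aryloxy group is slow with PPh3.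

Step 8
Reactants: 11 2-{4-methoxy-2-(methoxymethoxy)-6-[(trimethylsilyl)ethynyl]phenoxy}-6-(methoxymethoxy)-4-methylbenzaldehyde
Product: 12 2-[2-ethynyl-4-methoxy-6-(methoxymethoxy)phenoxy]-6-(methoxymethoxy)-4-methylbenzaldehyde
Conditions: K2CO3 (cat.), MeOH, rt
Reagents that add atoms: none
Why: Base-mediated protodesilylation of the alkynylsilane by methoxide; aldehyde, MOM ethers and diaryl ether are inert.

Step 9
Reactants: 12 2-[2-ethynyl-4-methoxy-6-(methoxymethoxy)phenoxy]-6-(methoxymethoxy)-4-methylbenzaldehyde; 3 2-bromo-4-methoxy-6-(methoxymethoxy)benzaldehyde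
Product: 13 2-({2-[2-formyl-3-(methoxymethoxy)-5-methylphenoxy]-5-methoxy-3-(methoxymethoxy)phenyl}ethynyl)-4-methoxy-6-(methoxymethoxy)benzaldehyde
Conditions: PdCl2(PPh3)2 (cat.), CuI (cat.), Et3N, THF, 60 °C
Reagents that add atoms: none
Why: Sonogashira coupling with a bromide activated for oxidative addition by its ortho formyl group; building block 3 is used a second time here, now as ring E.

Step 10
Reactants: 13 2-({2-[2-formyl-3-(methoxymethoxy)-5-methylphenoxy]-5-methoxy-3-(methoxymethoxy)phenyl}ethynyl)-4-methoxy-6-(methoxymethoxy)benzaldehyde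
Product: 14 2-({2-[2-carboxy-3-(methoxymethoxy)-5-methylphenoxy]-5-methoxy-3-(methoxymethoxy)phenyl}ethynyl)-4-methoxy-6-(methoxymethoxy)benzoic acid
Conditions: NaClO2, NaH2PO4, 2-methyl-2-butene, t-BuOH/THF/H2O, 0 °C → rt
Reagents that add atoms: sodium chlorite, [Na+].[O-]Cl=O
Why: Pinnick oxidation converts both non-enolisable aryl aldehydes into acids at about pH 4, where MOM ethers and the alkyne persist, and 2-methyl-2-butene traps the hypochlorous acid that would chlorinate the electron-rich rings.

Step 11
Reactants: 14 2-({2-[2-carboxy-3-(methoxymethoxy)-5-methylphenoxy]-5-methoxy-3-(methoxymethoxy)phenyl}ethynyl)-4-methoxy-6-(methoxymethoxy)benzoic acid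
Product: 16 methyl 2-(2-{(Z)-[6-methoxy-4-(methoxymethoxy)-3-oxo-2-benzofuran-1(3H)-ylidene]methyl}-4-methoxy-6-(methoxymethoxy)phenoxy)-6-(methoxymethoxy)-4-methylbenzoate, via phthalide acid 15 (not isolated)
Conditions: DBU, MeCN, 60 °C; then MeI, rt
Reagents that add atoms: iodomethane, CI
Why: Base-mediated 5-exo-dig anti addition of the ring E carboxylate across the alkyne gives the Z enol lactone (the preferred mode without acid or electrophilic metal, which would favour 6-endo closure); the ring A carboxylate cannot reach the alkyne and is then esterified by SN2 methylation.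

Step 12
Reactants: 17 orcinol (5-methylbenzene-1,3-diol)
Product: 18 1,3-bis(methoxymethoxy)-5-methylbenzene
Conditions: MOMCl, i-Pr2NEt, CH2Cl2, 0 °C → rt
Reagents that add atoms: chloromethyl methyl ether (MOMCl), COCCl
Why: Double MOM protection by O-alkylation; the two OMOM groups later direct lithiation to the carbon between them.

Step 13
Reactants: 18 1,3-bis(methoxymethoxy)-5-methylbenzene; 16 methyl 2-(2-{(Z)-[6-methoxy-4-(methoxymethoxy)-3-oxo-2-benzofuran-1(3H)-ylidene]methyl}-4-methoxy-6-(methoxymethoxy)phenoxy)-6-(methoxymethoxy)-4-methylbenzoate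
Product: 22 methyl 2-(2-{3-[2,6-bis(methoxymethoxy)-4-methylphenyl]-6-methoxy-4-(methoxymethoxy)-1-oxo-1H-inden-2-yl}-4-methoxy-6-(methoxymethoxy)phenoxy)-6-(methoxymethoxy)-4-methylbenzoate, via aryllithium 19 (not isolated), via keto-enolate 20 (not isolated), via aldolate 21 (not isolated)
Conditions: 18 (1.3 equiv), n-BuLi (1.25 equiv), THF, 0 °C; 16, −78 → −20 °C; then MeOH, 50 °C
Reagents that add atoms: none
Why: Aryllithium 19, formed by lithiation of 18 at the carbon flanked by both OMOM groups, adds to the lactone carbonyl of 16; the adduct collapses with loss of the enolate oxygen, so the temporary phthalide ring opens to keto-enolate 20, whose enolate carbon (future C2) attacks the new diaryl ketone (future C3) to give aldolate 21, and LiOMe released on adding MeOH brings about E1cB loss of hydroxide to the indenone. The closest known reaction type is the conversion of 3-benzylidenephthalides into 2,3-diarylindenones with aryl Grignard or aryllithium reagents, together with the base-mediated aldol condensation of benzyl ketones with diaryl 1,2-diketones that gives tetraarylcyclopentadienones. Ring C closes by a 5-(enolendo)-exo-trig intramolecular aldol addition that forms the C2–C3 bond, and dehydration to the conjugated enone makes the closure irreversible. The two stereocentres of 21 (C2 and C3) arise without control and are both destroyed in the elimination. The step needs chemoselectivity for the lactone carbonyl over the ring A methyl ester and over the new ketone: the strained, planar enol lactone has one ortho substituent and an enolate leaving group and should react at low temperature, whereas the di-ortho-substituted ester and the tri-ortho-substituted ketone need much higher temperatures with a di-ortho-substituted aryllithium, and the ketone is also consumed intramolecularly. Regiochemistry is fixed by the precursor, because the lactone carbonyl carbon can only become C3 and the enol carbon only C1.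

Step 14
Reactants: 22 methyl 2-(2-{3-[2,6-bis(methoxymethoxy)-4-methylphenyl]-6-methoxy-4-(methoxymethoxy)-1-oxo-1H-inden-2-yl}-4-methoxy-6-(methoxymethoxy)phenoxy)-6-(methoxymethoxy)-4-methylbenzoate
Product: 23 Ascomindone B
Conditions: HCl (3 M aq.), MeOH/THF, 50 °C, under N2
Reagents that add atoms: none
Why: Acid-catalysed acetal cleavage (transacetalisation to dimethoxymethane) should remove all five MOM groups, while the aryl methyl ethers, the methyl ester (in methanol) and the indenone are stable to dilute HCl.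

**Compound list**

1 | 2-bromo-4,6-dimethoxybenzaldehyde | COc1cc(Br)c(C=O)c(OC)c1 | starting material
2 | 2-bromo-6-hydroxy-4-methoxybenzaldehyde | COc1cc(O)c(C=O)c(Br)c1 | intermediate
3 | 2-bromo-4-methoxy-6-(methoxymethoxy)benzaldehyde | COCOc1cc(OC)cc(Br)c1C=O | intermediate
4 | 2-bromo-4-methoxy-6-(methoxymethoxy)phenyl formate (not isolated) | COCOc1cc(OC)cc(Br)c1OC=O | intermediate
5 | 2-bromo-4-methoxy-6-(methoxymethoxy)phenol | COCOc1cc(OC)cc(Br)c1O | intermediate
6 | 3-fluoro-5-methylphenol | Cc1cc(O)cc(F)c1 | starting material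
7 | 1-fluoro-3-(methoxymethoxy)-5-methylbenzene | COCOc1cc(C)cc(F)c1 | intermediate
8 | [2-fluoro-6-(methoxymethoxy)-4-methylphenyl]lithium (not isolated) | [Li]c1c(F)cc(C)cc1OCOC | intermediate
9 | 2-fluoro-6-(methoxymethoxy)-4-methylbenzaldehyde | COCOc1cc(C)cc(F)c1C=O | intermediate
10 | 2-[2-bromo-4-methoxy-6-(methoxymethoxy)phenoxy]-6-(methoxymethoxy)-4-methylbenzaldehyde | COCOc1cc(C)cc(Oc2c(Br)cc(OC)cc2OCOC)c1C=O | intermediate
11 | 2-{4-methoxy-2-(methoxymethoxy)-6-[(trimethylsilyl)ethynyl]phenoxy}-6-(methoxymethoxy)-4-methylbenzaldehyde | COCOc1cc(C)cc(Oc2c(OCOC)cc(OC)cc2C#C[Si](C)(C)C)c1C=O | intermediate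
12 | 2-[2-ethynyl-4-methoxy-6-(methoxymethoxy)phenoxy]-6-(methoxymethoxy)-4-methylbenzaldehyde | COCOc1cc(C)cc(Oc2c(OCOC)cc(OC)cc2C#C)c1C=O | intermediate
13 | 2-({2-[2-formyl-3-(methoxymethoxy)-5-methylphenoxy]-5-methoxy-3-(methoxymethoxy)phenyl}ethynyl)-4-methoxy-6-(methoxymethoxy)benzaldehyde | COCOc1cc(C)cc(Oc2c(OCOC)cc(OC)cc2C#Cc2cc(OC)cc(OCOC)c2C=O)c1C=O | intermediate
14 | 2-({2-[2-carboxy-3-(methoxymethoxy)-5-methylphenoxy]-5-methoxy-3-(methoxymethoxy)phenyl}ethynyl)-4-methoxy-6-(methoxymethoxy)benzoic acid | COCOc1cc(C)cc(Oc2c(OCOC)cc(OC)cc2C#Cc2cc(OC)cc(OCOC)c2C(=O)O)c1C(=O)O | intermediate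
15 | 2-(2-{(Z)-[6-methoxy-4-(methoxymethoxy)-3-oxo-2-benzofuran-1(3H)-ylidene]methyl}-4-methoxy-6-(methoxymethoxy)phenoxy)-6-(methoxymethoxy)-4-methylbenzoic acid (Z enol lactone, not isolated) | COCOc1cc(C)cc(Oc2c(OCOC)cc(OC)cc2/C=C2\OC(=O)c3c(OCOC)cc(OC)cc32)c1C(=O)O | intermediate
16 | methyl 2-(2-{(Z)-[6-methoxy-4-(methoxymethoxy)-3-oxo-2-benzofuran-1(3H)-ylidene]methyl}-4-methoxy-6-(methoxymethoxy)phenoxy)-6-(methoxymethoxy)-4-methylbenzoate (Z enol lactone) | COCOc1cc(C)cc(Oc2c(OCOC)cc(OC)cc2/C=C2\OC(=O)c3c(OCOC)cc(OC)cc32)c1C(=O)OC | intermediate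
17 | orcinol (5-methylbenzene-1,3-diol) | Cc1cc(O)cc(O)c1 | starting material
18 | 1,3-bis(methoxymethoxy)-5-methylbenzene | COCOc1cc(C)cc(OCOC)c1 | intermediate
19 | [2,6-bis(methoxymethoxy)-4-methylphenyl]lithium (not isolated) | [Li]c1c(OCOC)cc(C)cc1OCOC | intermediate
20 | lithium enolate (E/Z mixture) of methyl 2-[2-(2-{2-[2,6-bis(methoxymethoxy)-4-methylbenzoyl]-5-methoxy-3-(methoxymethoxy)phenyl}-2-oxoethyl)-4-methoxy-6-(methoxymethoxy)phenoxy]-6-(methoxymethoxy)-4-methylbenzoate (not isolated) | COCOc1cc(C)cc(Oc2c(OCOC)cc(OC)cc2C=C(O[Li])c2cc(OC)cc(OCOC)c2C(=O)c2c(OCOC)cc(C)cc2OCOC)c1C(=O)OC | intermediate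
21 | lithium alkoxide of methyl 2-(2-{1-[2,6-bis(methoxymethoxy)-4-methylphenyl]-1-hydroxy-5-methoxy-7-(methoxymethoxy)-3-oxo-2,3-dihydro-1H-inden-2-yl}-4-methoxy-6-(methoxymethoxy)phenoxy)-6-(methoxymethoxy)-4-methylbenzoate (racemic, mixture of diastereomers at the two ring carbons, configuration not controlled; not isolated) | COCOc1cc(C)cc(Oc2c(OCOC)cc(OC)cc2C2C(=O)c3cc(OC)cc(OCOC)c3C2(O[Li])c2c(OCOC)cc(C)cc2OCOC)c1C(=O)OC | intermediate
22 | methyl 2-(2-{3-[2,6-bis(methoxymethoxy)-4-methylphenyl]-6-methoxy-4-(methoxymethoxy)-1-oxo-1H-inden-2-yl}-4-methoxy-6-(methoxymethoxy)phenoxy)-6-(methoxymethoxy)-4-methylbenzoate | COCOc1cc(C)cc(Oc2c(OCOC)cc(OC)cc2C2=C(c3c(OCOC)cc(C)cc3OCOC)c3c(OCOC)cc(OC)cc3C2=O)c1C(=O)OC | intermediate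
23 | Ascomindone B, methyl 2-{2-[3-(2,6-dihydroxy-4-methylphenyl)-4-hydroxy-6-methoxy-1-oxo-1H-inden-2-yl]-6-hydroxy-4-methoxyphenoxy}-6-hydroxy-4-methylbenzoate (achiral) | COC(=O)c1c(O)cc(C)cc1Oc1c(O)cc(OC)cc1C1=C(c2c(O)cc(C)cc2O)c2c(O)cc(OC)cc2C1=O | target

**Step count**

Total: 14 steps.
Longest linear sequence: 11 steps (steps 1, 2, 3, 6, 7, 8, 9, 10, 11, 13, 14).

**Steps most likely to fail**

Step 13. Chemoselectivity may be lost: at temperatures where the chelated aryllithium 19 attacks the lactone at a useful rate, it may also add to the methyl ester of ring A, since di-ortho-alkoxy aryllithiums are known to add even to di-ortho-substituted benzoates on warming. The fallback sets out from 15 and comes back at 22. Acid 15 is isolated from step 11 by leaving out MeI and converted with LiN(SiMe3)2 (1 equiv, THF, −78 °C) into its lithium carboxylate, which accepts no carbon nucleophile. Treatment with 19 and then MeOH as in step 13 should give 2-(2-{3-[2,6-bis(methoxymethoxy)-4-methylphenyl]-6-methoxy-4-(methoxymethoxy)-1-oxo-1H-inden-2-yl}-4-methoxy-6-(methoxymethoxy)phenoxy)-6-(methoxymethoxy)-4-methylbenzoic acid F1. SN2 methylation of F1 with MeI and K2CO3 in DMF, with no free phenol present, then gives 22.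

Step 11. The 6-endo-dig closure to the isocoumarin may compete with the 5-exo-dig closure, because the electron-rich ring B polarises the alkyne and the di-ortho-substituted carboxylate is twisted. An isocoumarin cannot enter step 13. The fallback sets out from 3 and 12 and comes back at 15. Pinnick oxidation of 3 (NaClO2, NaH2PO4, 2-methyl-2-butene) gives 2-bromo-4-methoxy-6-(methoxymethoxy)benzoic acid F2. Coupling of F2 with 12 (PdCl2(PPh3)2, CuI, Et3N, DMF, 80 °C) forms 2-({2-[2-formyl-3-(methoxymethoxy)-5-methylphenoxy]-5-methoxy-3-(methoxymethoxy)phenyl}ethynyl)-4-methoxy-6-(methoxymethoxy)benzoic acid F3 in the flask. Its metal-bound alkyne is attacked by the neighbouring carboxylate in the 5-exo mode, the known outcome of Castro–Stephens-type couplings of ortho-halobenzoic acids with arylacetylenes, to give 2-(2-{(Z)-[6-methoxy-4-(methoxymethoxy)-3-oxo-2-benzofuran-1(3H)-ylidene]methyl}-4-methoxy-6-(methoxymethoxy)phenoxy)-6-(methoxymethoxy)-4-methylbenzaldehyde F4. Pinnick oxidation of the ring A aldehyde of F4 gives 15, which is methylated as in the second half of step 11.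

Step 6. The SNAr of the di-ortho-substituted, oxidation-prone phenoxide of 5 may be slow enough for the phenoxide to decompose by air oxidation before the ether forms. The fallback sets out from 5 and comes back at 10; it uses a more electrophilic, less hindered partner and builds the ring A oxygen afterwards. Reaction of 5 with commercial 2,6-difluoro-4-methylbenzaldehyde (Cc1cc(F)c(C=O)c(F)c1; K2CO3, DMF, 50 °C) gives 2-[2-bromo-4-methoxy-6-(methoxymethoxy)phenoxy]-6-fluoro-4-methylbenzaldehyde F5. A second SNAr with the sodium alkoxide of 2-(methylsulfonyl)ethanol (NaH, DMF, 0 °C → rt) gives 2-[2-bromo-4-methoxy-6-(methoxymethoxy)phenoxy]-4-methyl-6-[2-(methylsulfonyl)ethoxy]benzaldehyde F6 in the flask. F6 loses methyl vinyl sulfone by base-induced β-elimination to give 2-[2-bromo-4-methoxy-6-(methoxymethoxy)phenoxy]-6-hydroxy-4-methylbenzaldehyde F7. MOM protection of F7 (MOMCl, i-Pr2NEt) gives 10.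

**Further compounds**

F1 | step 13 | 2-(2-{3-[2,6-bis(methoxymethoxy)-4-methylphenyl]-6-methoxy-4-(methoxymethoxy)-1-oxo-1H-inden-2-yl}-4-methoxy-6-(methoxymethoxy)phenoxy)-6-(methoxymethoxy)-4-methylbenzoic acid | COCOc1cc(C)cc(Oc2c(OCOC)cc(OC)cc2C2=C(c3c(OCOC)cc(C)cc3OCOC)c3c(OCOC)cc(OC)cc3C2=O)c1C(=O)O
F2 | step 11 | 2-bromo-4-methoxy-6-(methoxymethoxy)benzoic acid | COCOc1cc(OC)cc(Br)c1C(=O)O
F3 | step 11 | 2-({2-[2-formyl-3-(methoxymethoxy)-5-methylphenoxy]-5-methoxy-3-(methoxymethoxy)phenyl}ethynyl)-4-methoxy-6-(methoxymethoxy)benzoic acid | COCOc1cc(C)cc(Oc2c(OCOC)cc(OC)cc2C#Cc2cc(OC)cc(OCOC)c2C(=O)O)c1C=O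
F4 | step 11 | 2-(2-{(Z)-[6-methoxy-4-(methoxymethoxy)-3-oxo-2-benzofuran-1(3H)-ylidene]methyl}-4-methoxy-6-(methoxymethoxy)phenoxy)-6-(methoxymethoxy)-4-methylbenzaldehyde | COCOc1cc(C)cc(Oc2c(OCOC)cc(OC)cc2/C=C2\OC(=O)c3c(OCOC)cc(OC)cc32)c1C=O
F5 | step 6 | 2-[2-bromo-4-methoxy-6-(methoxymethoxy)phenoxy]-6-fluoro-4-methylbenzaldehyde | Cc1cc(F)c(C=O)c(Oc2c(Br)cc(OC)cc2OCOC)c1
F6 | step 6 | 2-[2-bromo-4-methoxy-6-(methoxymethoxy)phenoxy]-4-methyl-6-[2-(methylsulfonyl)ethoxy]benzaldehyde | Cc1cc(OCCS(C)(=O)=O)c(C=O)c(Oc2c(Br)cc(OC)cc2OCOC)c1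
F7 | step 6 | 2-[2-bromo-4-methoxy-6-(methoxymethoxy)phenoxy]-6-hydroxy-4-methylbenzaldehyde | Cc1cc(O)c(C=O)c(Oc2c(Br)cc(OC)cc2OCOC)c1
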